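**Retrosynthetic overview**

1. Target 24 ⇐ Luche reduction and phenol unmasking of 9-keto ester 22 ⇐ 6α-alcohol 20 + acid 21 ⇐ hydroxyl-directed reduction of ene-dione 19.
2. 19 ⇐ oxidation and desilylation of 17 ⇐ reductive opening (SmI2) of the ether bridge of tricycle 16, which also installs H-5.
3. Key disconnection: 16 ⇐ intramolecular oxidopyrylium–alkene [5+2] cycloaddition of ylide 15, closing the cyclopentane and the ether-bridged cycloheptenone together and creating the quaternary C1.
4. 15 ⇐ Achmatowicz pyranone 13 ⇐ furyl carbinol 12 ⇐ 4-methyl-2-furyllithium 9 + dioxolanone 7.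
5. 7 ⇐ Seebach alkylation of acetal 3 (from hydroxy acid 1) with triflate 5, which sets C4. Ring order: pyranone (step 7, later the ether bridge), then the five- and seven-membered carbocycles together (step 8).

Assumption: (R)-2-hydroxy-3-methylbutanoic acid (also one step from D-valine) is accepted as a cheap commercial starting material; bicyclic compounds are named on the daucane skeleton (C1 = ring-fusion carbon with CH3, C4 = carbinol carbon with isopropyl, C5 = ring-fusion CH, C6–C10 = rest of the seven-membered ring with CH3 on C8; α = face of H-5, β = face of the C1 methyl).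

**Route**

Step 1
Reactants: 1 (R)-2-hydroxy-3-methylbutanoic acid; 2 pivalaldehyde
Product: 3 (2R,5R)-2-tert-butyl-5-(propan-2-yl)-1,3-dioxolan-4-one
Conditions: TsOH·H2O (cat.), pentane, reflux, Dean–Stark
Reagents that add atoms: none
Why: Acid-catalysed acetalisation (Seebach self-regeneration of stereocentres) gives the cis dioxolanone, which stores the configuration of 1 at the acetal carbon.

Step 2
Reactants: 4 3-methylbut-3-en-1-ol
Product: 5 3-methylbut-3-en-1-yl trifluoromethanesulfonate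
Conditions: Tf2O, 2,6-lutidine, CH2Cl2, −78 °C
Reagents that add atoms: trifluoromethanesulfonic anhydride, O=S(=O)(OS(=O)(=O)C(F)(F)F)C(F)(F)F
Why: O-Sulfonylation of the primary alcohol gives a triflate reactive enough to alkylate a hindered enolate at low temperature.

Step 3
Reactants: 3 (2R,5R)-2-tert-butyl-5-(propan-2-yl)-1,3-dioxolan-4-one; 5 3-methylbut-3-en-1-yl trifluoromethanesulfonate
Product: 7 (2R,5R)-2-tert-butyl-5-(3-methylbut-3-en-1-yl)-5-(propan-2-yl)-1,3-dioxolan-4-one, via lithium enolate 6 (not isolated)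
Conditions: LiN(iPr)2, THF, −78 °C; then 5, −78 to −40 °C
Reagents that add atoms: none
Why: Seebach enolate alkylation (SN2 on the triflate) occurs anti to the tert-butyl group, so the new chain replaces the former α-hydrogen with retention and fixes the quaternary carbinol centre (C4 of the skeleton).

Step 4
Reactants: 7 (2R,5R)-2-tert-butyl-5-(3-methylbut-3-en-1-yl)-5-(propan-2-yl)-1,3-dioxolan-4-one; 8 3-methylfuran
Product: 10 (2R)-2-hydroxy-5-methyl-1-(4-methylfuran-2-yl)-2-(propan-2-yl)hex-5-en-1-one, via 4-methyl-2-furyllithium 9 (not isolated)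
Conditions: 8, n-BuLi, TMEDA, THF, −78 to 0 °C; then 7, −78 °C; aq. NH4Cl
Reagents that add atoms: none
Why: α-Lithiation of 3-methylfuran at the less hindered C5 and nucleophilic acyl addition to the dioxolanone give, after loss of pivalaldehyde from the hemiketal, the α-hydroxy ketone (a minor 3-methyl-2-furyl isomer is removed by chromatography).

Step 5
Reactants: 10 (2R)-2-hydroxy-5-methyl-1-(4-methylfuran-2-yl)-2-(propan-2-yl)hex-5-en-1-one
Product: 11 (2R)-5-methyl-1-(4-methylfuran-2-yl)-2-(propan-2-yl)-2-(triethylsilyloxy)hex-5-en-1-one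
Conditions: TESOTf, 2,6-lutidine, CH2Cl2, −78 to 0 °C
Reagents that add atoms: triethylsilyl trifluoromethanesulfonate, CC[Si](CC)(CC)OS(=O)(=O)C(F)(F)F
Why: Silylation of the tertiary alcohol with a silyl triflate prevents internal ketal formation with the later pyranone.

Step 6
Reactants: 11 (2R)-5-methyl-1-(4-methylfuran-2-yl)-2-(propan-2-yl)-2-(triethylsilyloxy)hex-5-en-1-one
Product: 12 (2R)-5-methyl-1-(4-methylfuran-2-yl)-2-(propan-2-yl)-2-(triethylsilyloxy)hex-5-en-1-ol (both C1 epimers)
Conditions: NaBH4, MeOH, 0 °C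
Reagents that add atoms: none
Why: Hydride reduction of the furyl ketone gives the furfuryl alcohol, whose configuration is irrelevant because this carbon becomes sp2 in step 8.

Step 7
Reactants: 12 (2R)-5-methyl-1-(4-methylfuran-2-yl)-2-(propan-2-yl)-2-(triethylsilyloxy)hex-5-en-1-ol (both C1 epimers)
Product: 13 6-hydroxy-5-methyl-2-[(3R)-2,6-dimethyl-3-(triethylsilyloxy)hept-6-en-3-yl]-2H-pyran-3(6H)-one (C2/C6 epimer mixture)
Conditions: VO(acac)2 (cat.), t-BuOOH, CH2Cl2, 0 °C to rt
Reagents that add atoms: tert-butyl hydroperoxide, CC(C)(C)OO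
Why: Achmatowicz rearrangement by hydroxyl-directed vanadium-catalysed oxidation of the furan gives the hydroxypyranone without touching the remote 1,1-disubstituted alkene.

Step 8
Reactants: 13 6-hydroxy-5-methyl-2-[(3R)-2,6-dimethyl-3-(triethylsilyloxy)hept-6-en-3-yl]-2H-pyran-3(6H)-one (C2/C6 epimer mixture)
Product: 16 5α,9α-epoxy-4β-(triethylsilyloxy)dauc-7-en-6-one, via acetoxypyranone 14 (not isolated), via oxidopyrylium ylide 15 (not isolated)
Conditions: Ac2O, Et3N, DMAP (cat.), MeCN, 0 °C; then 70 °C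
Reagents that add atoms: none
Why: Acetylation and base-induced loss of acetic acid give the 3-oxidopyrylium ylide, whose intramolecular oxidopyrylium–alkene [5+2] cycloaddition closes the cyclopentane and the ether-bridged cycloheptenone at once; the three-carbon tether enforces the exo mode (C1 methyl endo, giving the trans-fused carbocyclic skeleton), and the C4 centre is expected to direct the face by placing its larger isopropyl group on the convex ether-bridge side and the silyloxy group next to the ring carbonyl (C1 methyl and C4 oxygen cis).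

Step 9
Reactants: 16 5α,9α-epoxy-4β-(triethylsilyloxy)dauc-7-en-6-one
Product: 17 9α-hydroxy-4β-(triethylsilyloxy)-5α-dauc-7-en-6-one
Conditions: SmI2, THF–MeOH, −78 °C
Reagents that add atoms: none
Why: Samarium diiodide reduction of the α-alkoxy ketone cleaves the bridgehead C5–O bond to a samarium enolate and the C9 alkoxide, and protonation of the enolate on the face just vacated by oxygen (proton relayed by the new C9 hydroxyl, and also the ring fusion that keeps C6 away from the 4α-isopropyl group) installs H-5α.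

Step 10
Reactants: 17 9α-hydroxy-4β-(triethylsilyloxy)-5α-dauc-7-en-6-one
Product: 18 4β-(triethylsilyloxy)-5α-dauc-7-ene-6,9-dione
Conditions: Dess–Martin periodinane, CH2Cl2, rt
Reagents that add atoms: none
Why: Dess–Martin oxidation of the allylic alcohol erases the C9 centre, which the bridge had delivered with the wrong (α) configuration, and gives the ene-dione.

Step 11
Reactants: 18 4β-(triethylsilyloxy)-5α-dauc-7-ene-6,9-dione
Product: 19 4β-hydroxy-5α-dauc-7-ene-6,9-dione
Conditions: HF·pyridine, THF, 0 °C to rt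
Reagents that add atoms: none
Why: Acidic fluoride desilylation frees the tertiary alcohol while avoiding base, under which this β-hydroxy ketone could undergo retro-aldol cleavage or oxa-Michael addition to the ene-dione.

Step 12
Reactants: 19 4β-hydroxy-5α-dauc-7-ene-6,9-dione
Product: 20 4β,6α-dihydroxy-5α-dauc-7-en-9-one
Conditions: Me4NBH(OAc)3, MeCN–AcOH, −30 °C
Reagents that add atoms: none
Why: Evans–Saksena hydroxyl-directed reduction: the C4 hydroxyl binds boron and delivers hydride intramolecularly only to the β-hydroxy ketone carbonyl (C6), giving the 1,3-anti diol (6α-OH) and leaving the remote C9 carbonyl untouched.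

Step 13
Reactants: 20 4β,6α-dihydroxy-5α-dauc-7-en-9-one; 21 4-acetoxy-3-methoxybenzoic acid
Product: 22 6α-(4-acetoxy-3-methoxybenzoyloxy)-4β-hydroxy-5α-dauc-7-en-9-one
Conditions: DCC, DMAP, CH2Cl2, 0 °C to rt
Reagents that add atoms: none
Why: Steglich esterification acylates the only secondary hydroxyl, the tertiary C4 hydroxyl being inert, and the phenol is masked as its acetate to prevent self-acylation.

Step 14
Reactants: 22 6α-(4-acetoxy-3-methoxybenzoyloxy)-4β-hydroxy-5α-dauc-7-en-9-one
Product: 24 6α-(4-hydroxy-3-methoxybenzoyloxy)-5α-dauc-7-ene-4β,9β-diol, via aryl acetate diol 23 (not isolated)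
Conditions: NaBH4, CeCl3·7H2O, MeOH, −78 °C; then K2CO3 (cat.), 0 °C
Reagents that add atoms: none
Why: Luche 1,2-reduction should deliver hydride to the C9 carbonyl from the α face, away from the axial C1 methyl, giving the 9β-alcohol, and brief carbonate methanolysis then cleaves only the phenolic acetate, which is far more labile than the hindered secondary aroyl ester.

**Compound list**

1 | (R)-2-hydroxy-3-methylbutanoic acid | OC(=O)[C@H](O)C(C)C | starting material
2 | pivalaldehyde (2,2-dimethylpropanal) | CC(C)(C)C=O | starting material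
3 | (2R,5R)-2-tert-butyl-5-(propan-2-yl)-1,3-dioxolan-4-one | O=C1O[C@H](C(C)(C)C)O[C@@H]1C(C)C | intermediate
4 | 3-methylbut-3-en-1-ol | CC(=C)CCO | starting material
5 | 3-methylbut-3-en-1-yl trifluoromethanesulfonate | CC(=C)CCOS(=O)(=O)C(F)(F)F | intermediate
6 | lithium (2R)-2-tert-butyl-5-(propan-2-yl)-1,3-dioxol-4-olate (lithium enolate of 3) | [Li]OC1=C(C(C)C)O[C@@H](C(C)(C)C)O1 | intermediate
7 | (2R,5R)-2-tert-butyl-5-(3-methylbut-3-en-1-yl)-5-(propan-2-yl)-1,3-dioxolan-4-one | O=C1O[C@H](C(C)(C)C)O[C@@]1(C(C)C)CCC(C)=C | intermediate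
8 | 3-methylfuran | Cc1ccoc1 | starting material
9 | (4-methylfuran-2-yl)lithium | [Li]c1cc(C)co1 | intermediate
10 | (2R)-2-hydroxy-5-methyl-1-(4-methylfuran-2-yl)-2-(propan-2-yl)hex-5-en-1-one | Cc1coc(c1)C(=O)[C@](O)(C(C)C)CCC(C)=C | intermediate
11 | (2R)-5-methyl-1-(4-methylfuran-2-yl)-2-(propan-2-yl)-2-(triethylsilyloxy)hex-5-en-1-one | Cc1coc(c1)C(=O)[C@](O[Si](CC)(CC)CC)(C(C)C)CCC(C)=C | intermediate
12 | (2R)-5-methyl-1-(4-methylfuran-2-yl)-2-(propan-2-yl)-2-(triethylsilyloxy)hex-5-en-1-ol (both C1 epimers) | Cc1coc(c1)C(O)[C@](O[Si](CC)(CC)CC)(C(C)C)CCC(C)=C | intermediate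
13 | 6-hydroxy-5-methyl-2-[(3R)-2,6-dimethyl-3-(triethylsilyloxy)hept-6-en-3-yl]-2H-pyran-3(6H)-one (C2/C6 epimer mixture) | OC1OC([C@](O[Si](CC)(CC)CC)(C(C)C)CCC(C)=C)C(=O)C=C1C | intermediate
14 | 5-methyl-3-oxo-2-[(3R)-2,6-dimethyl-3-(triethylsilyloxy)hept-6-en-3-yl]-3,6-dihydro-2H-pyran-6-yl acetate | CC(=O)OC1OC([C@](O[Si](CC)(CC)CC)(C(C)C)CCC(C)=C)C(=O)C=C1C | intermediate
15 | 5-methyl-2-[(3R)-2,6-dimethyl-3-(triethylsilyloxy)hept-6-en-3-yl]pyrylium-3-olate | Cc1c[o+]c([C@](O[Si](CC)(CC)CC)(C(C)C)CCC(C)=C)c([O-])c1 | intermediate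
16 | 5α,9α-epoxy-4β-(triethylsilyloxy)dauc-7-en-6-one | O=C2C=C(C)[C@@H]4C[C@@]3(C)CC[C@@](O[Si](CC)(CC)CC)(C(C)C)[C@]23O4 | intermediate
17 | 9α-hydroxy-4β-(triethylsilyloxy)-5α-dauc-7-en-6-one | O=C2C=C(C)[C@@H](O)C[C@@]3(C)CC[C@@](O[Si](CC)(CC)CC)(C(C)C)[C@H]23 | intermediate
18 | 4β-(triethylsilyloxy)-5α-dauc-7-ene-6,9-dione | O=C2C=C(C)C(=O)C[C@@]3(C)CC[C@@](O[Si](CC)(CC)CC)(C(C)C)[C@H]23 | intermediate
19 | 4β-hydroxy-5α-dauc-7-ene-6,9-dione | O=C2C=C(C)C(=O)C[C@@]3(C)CC[C@@](O)(C(C)C)[C@H]23 | intermediate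
20 | 4β,6α-dihydroxy-5α-dauc-7-en-9-one | O[C@H]2C=C(C)C(=O)C[C@@]3(C)CC[C@@](O)(C(C)C)[C@H]23 | intermediate
21 | 4-acetoxy-3-methoxybenzoic acid | COc1cc(C(=O)O)ccc1OC(C)=O | starting material
22 | 6α-(4-acetoxy-3-methoxybenzoyloxy)-4β-hydroxy-5α-dauc-7-en-9-one | COc1cc(C(=O)O[C@H]2C=C(C)C(=O)C[C@@]3(C)CC[C@@](O)(C(C)C)[C@H]23)ccc1OC(C)=O | intermediate
23 | 6α-(4-acetoxy-3-methoxybenzoyloxy)-5α-dauc-7-ene-4β,9β-diol | COc1cc(C(=O)O[C@H]2C=C(C)[C@H](O)C[C@@]3(C)CC[C@@](O)(C(C)C)[C@H]23)ccc1OC(C)=O | intermediate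
24 | 6α-(4-hydroxy-3-methoxybenzoyloxy)-5α-dauc-7-ene-4β,9β-diol = (3R,3aS,4S,7R,8aR)-3,7-dihydroxy-6,8a-dimethyl-3-(propan-2-yl)-1,2,3,3a,4,7,8,8a-octahydroazulen-4-yl 4-hydroxy-3-methoxybenzoate | COc1cc(C(=O)O[C@H]2C=C(C)[C@H](O)C[C@@]3(C)CC[C@@](O)(C(C)C)[C@H]23)ccc1O | target

**Step count and risks**

Total steps: 14. Longest linear sequence: 13 (steps 1 and 3–14).

The three steps I rank as most likely to fail are 9, 14 and 3. The face selectivity of step 8 rests on the steric argument given there; no later step can correct C1.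

Step 9 is the most exposed. The bridging oxygen is α to the ketone at C5 but also allylic (γ to the ketone) at C9, so SmI2 could break the C9–O bond instead. The fallback sets out from 16 and returns at 18. It accepts that mode of cleavage, which gives the tertiary α-ketol 5α-hydroxy-4β-(triethylsilyloxy)dauc-7-en-6-one F2. A second SmI2 reduction (THF–HMPA, t-BuOH) removes the α-hydroxyl to give 4β-(triethylsilyloxy)-5α-dauc-7-en-6-one F3. Allylic oxidation of the C9 methylene with CrO3·3,5-dimethylpyrazole then gives ene-dione 18, so the C9 oxygen comes from oxidation rather than from the bridge.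

Step 14 may deliver hydride from the β face if the C6 ester shields the α face more than the C1 methyl shields the β face. The fallback sets out from 22 and returns at 24. The same reduction then gives the epimeric alcohol 6α-(4-acetoxy-3-methoxybenzoyloxy)-5α-dauc-7-ene-4β,9α-diol F4. This is inverted by a Mitsunobu reaction with formic acid (PPh3, DIAD) to the formate 6α-(4-acetoxy-3-methoxybenzoyloxy)-9β-formyloxy-5α-dauc-7-en-4β-ol F5. K2CO3 in MeOH then removes the formate and the phenolic acetate to give 24.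

Step 3 asks a hindered, thermally fragile enolate to react with an unactivated primary electrophile. The fallback sets out from 3 (through enolate 6) and returns at 7. It replaces SN2 alkylation by conjugate addition of 6 to methyl vinyl ketone, giving (2R,5R)-2-tert-butyl-5-(3-oxobutyl)-5-(propan-2-yl)-1,3-dioxolan-4-one F1 with the same anti-to-tert-butyl selectivity. Wittig methylenation (Ph3P=CH2, THF, 0 °C) then gives 7.

**Further compounds**

F1 | step 3 | (2R,5R)-2-tert-butyl-5-(3-oxobutyl)-5-(propan-2-yl)-1,3-dioxolan-4-one | O=C1O[C@H](C(C)(C)C)O[C@@]1(C(C)C)CCC(C)=O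
F2 | step 9 | 5α-hydroxy-4β-(triethylsilyloxy)dauc-7-en-6-one | O=C2C=C(C)CC[C@@]3(C)CC[C@@](O[Si](CC)(CC)CC)(C(C)C)[C@]23O
F3 | step 9 | 4β-(triethylsilyloxy)-5α-dauc-7-en-6-one | O=C2C=C(C)CC[C@@]3(C)CC[C@@](O[Si](CC)(CC)CC)(C(C)C)[C@H]23
F4 | step 14 | 6α-(4-acetoxy-3-methoxybenzoyloxy)-5α-dauc-7-ene-4β,9α-diol | COc1cc(C(=O)O[C@H]2C=C(C)[C@@H](O)C[C@@]3(C)CC[C@@](O)(C(C)C)[C@H]23)ccc1OC(C)=O
F5 | step 14 | 6α-(4-acetoxy-3-methoxybenzoyloxy)-9β-formyloxy-5α-dauc-7-en-4β-ol | COc1cc(C(=O)O[C@H]2C=C(C)[C@H](OC=O)C[C@@]3(C)CC[C@@](O)(C(C)C)[C@H]23)ccc1OC(C)=O
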